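## The problem

Compound 17 is a 9,9'-epoxylignan: a 3,4-trans-disubstituted oxolane whose two oxygen-bound ring carbons (C9 and C9') are bare methylenes. C8' carries a guaiacylmethyl group (C7') and C8 carries a syringyl carbinol (C7). Three contiguous stereocentres have to be set: C7 (S), C8 (R) and C8' (R). The two ring centres have no resident neighbour to lean on, so their absolute configuration must come from outside. Their trans relation, however, can be inherited from an E-alkene, and C7 can be set from C8 by 1,2-induction if it is made last from a ketone. The C7 alcohol is the delicate group: it is benzylic to an electron-rich ring with a free para-hydroxyl, so it ionises under acid (quinone methide, epimerisation, elimination) and is open to hydrogenolysis, and the free phenols are oxidation-prone. Once C7 is a carbonyl, the C8–H is acidic and the ring oxygen sits β to it, so strong base invites epimerisation or retro-oxa-Michael ring opening. The enabling feature is the unsubstituted C9–O–C9' bridge across the C8–C8' bond, which is the retron of formaldehyde O-methylide added to a C8=C8' alkene activated by a C7 acyl group.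

## Retrosynthesis

**17 from 16.** The two phenolic O–benzyl bonds are cut last. Benzyl ethers are the one phenol protection that survives fluoride, organolithium, hydride and aluminium amide, and both fall in a single neutral hydrogenolysis. The forward step must spare the C7–O bond.

**16 from 15.** The C7–H bond is cut, leaving aryl ketone 15. The neighbouring cut, C7–aryl at the aldehyde level, would by the same Felkin–Anh preference deliver 7R. Adding hydride last turns the same preference into 7S. The forward reaction must be face-selective and cold enough not to enolise C8.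

**15 from 11 and 14.** The C7–aryl bond is cut to the N-methoxy-N-methylamide 11 and aryllithium 14, which stops cleanly at the ketone. Reagent 14 comes from bromide 13 by bromine–lithium exchange, and 13 from commercial phenol 12 by benzylation. This removes the whole syringyl unit and leaves a compound with only the two ring stereocentres.

**11 from 10.** The acyl C–N bond is exchanged, so the chiral auxiliary of 10 is released as sultam 3 for recovery. The N-acyl sulfonamide is activated enough for direct aminolysis.

**10 from 6 and 9.** Both ring C–C bonds, C8–C9 and C8'–C9', are cut at once, giving the E-enoyl sultam 6 and ylide 9, released from chloro ether 8. Closing the ring through a C–O bond instead would need both CH2O arms built separately and a later choice between three hydroxyl groups. The cycloaddition gives the ring at its final oxidation level, and the E geometry fixes trans. Facial control through a chiral Lewis acid on an achiral imide was weighed and set aside. Fluoride would strip a magnesium-type centre as its insoluble fluoride, and the ylide adds to unactivated enoyl compounds anyway, so a racemic background path would remain. A covalently bound (2S)-bornane-10,2-sultam needs no metal, has close precedent with sulfur and nitrogen ylides under the same conditions, and makes the minor isomer a separable diastereomer.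

**6 from 2 and 5.** The C8=C8' double bond is cut by cross-metathesis into O-benzyleugenol 2 and N-acryloyl sultam 5. The alternative, carbonyl olefination of an arylacetaldehyde under base, risks shifting the double bond towards the arene. Ether 2 comes from eugenol 1, and 5 from sultam 3 through its sodium salt 4.

**8 from 7.** The O–CH2Cl bond is cut: chloromethylation of trimethylsilylmethanol 7 with formaldehyde and HCl.

## Roads not taken

Alternative 1: The cut is at the two exocyclic bonds C7–C8 and C7'–C8' on a preformed five-membered ring. Lithiated dithiane A3 adds conjugately to C8 of menthyloxybutenolide A2, anti to the acetal substituent, and the enolate is alkylated at C8' by benzyl bromide A4 to give all-trans lactone A1. This is well-established chemistry for lignans, brings in both aryl groups in one flask, and takes its stereocontrol from a crystalline enantiopure acetal. In predictability of the stereochemical outcome it is the better road. Its weakness for 17 is oxidation level: in A1, C9' is a lactone carbonyl and C9 an acetal. The ring therefore has to be reduced open and closed again as an ether while the C7 oxygen is kept from cyclising, and the dithiane must be unmasked on an electron-rich arene before the C7 reduction. That is some six or seven operations after the coupling. The chosen plan sets against this a ring formed at the correct oxidation level with both ring centres in one step and four steps to the target, at the price of a key step unproven in its asymmetric form.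

Alternative 2: No skeletal bond is cut; C9–Si and C8–H are formed on a temporary tether. The hydrodimethylsilyl ether A6 of the C7 allylic alcohol undergoes intramolecular hydrosilylation with Pt2[(CH2=CHSiMe2)2O]3 to give oxasilacyclopentane A5, with the C7 aryl group and the C8 branch cis. The step is mild, compatible with benzyl ethers and fully precedented. It fixes C8 relative to C7 without any ketone reduction, which is a real advantage over the chosen plan's reliance on Felkin–Anh control at C7. Against it: the step builds neither a C–C bond nor the oxolane. C7 and C8' must each be set beforehand by separate asymmetric operations, and the resident C8' centre next to the alkene may oppose the tether's preference. After C–Si oxidation the C9/C9' diol must be closed while the ionisable C7–OH is masked. The route is the longest of the four. The chosen plan answers with step economy and a reagent-controlled reduction held in reserve for C7.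

Alternative 3: The cut is at C9'–C8' and C7'–aryl. Cathodic reduction of N-hydroxyphthalimide ester A8 with NiBr2(dme) and 4,4'-di-tert-butyl-2,2'-bipyridine releases an alkoxymethyl radical that closes 5-exo onto the vinyl group. The resulting C7' radical is captured by nickel and arylated by iodide A9, giving A7. The merits are real: ring closure and guaiacyl attachment in one step, C7 and C8 already in place so no late reduction, and A7 only two deprotections from 17. The weak points are that C8' is set only by the substrate, and the trans preference of such radical closures is usually modest with no reagent to improve it. A8 must already hold two stereocentres, a vinyl group and an O-alkylated glycolate. The cascade also competes with reduction or direct arylation of the first radical. In novelty risk it is no worse than the chosen plan. The chosen plan sets against it a stereospecific trans outcome, auxiliary control of the absolute sense, and a diastereomer separation that guarantees stereochemical purity.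

Key step: step 5

Remark on the chemistry: lignan numbering is used for atoms, and the (2S)-sultam is assumed to steer the ylide to the face away from its pseudo-axial sulfonyl oxygen (si face of C8), as in uncatalysed dipolar cycloadditions to N-enoyl bornane-10,2-sultams.

## Route

Step 1
Reactants: 1 eugenol (4-allyl-2-methoxyphenol)
Product: 2 4-allyl-1-(benzyloxy)-2-methoxybenzene
Conditions: BnBr, K2CO3, acetone, reflux
Reagents that add atoms: benzyl bromide, BrCc1ccccc1
Why: Williamson ether synthesis on the phenoxide; the benzyl ether tolerates the metathesis catalyst, CsF, the organolithium and the hydride used later and is removed in the last step.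

Step 2
Reactants: 3 (2S)-bornane-10,2-sultam [(1R)-(+)-2,10-camphorsultam]
Product: 5 (2S)-N-acryloylbornane-10,2-sultam, via sodium sultamide 4 (not isolated)
Conditions: NaH, toluene, 0 °C to rt; then acryloyl chloride, BHT (trace), 0 °C to rt
Reagents that add atoms: acryloyl chloride, C=CC(Cl)=O
Why: N-acylation of the sodium sulfonamide anion 4 with an acid chloride, the standard way to load enoyl groups onto the camphorsultam; the radical inhibitor keeps the acrylamide from polymerising.

Step 3
Reactants: 2 4-allyl-1-(benzyloxy)-2-methoxybenzene (twofold excess), 5 (2S)-N-acryloylbornane-10,2-sultam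
Product: 6 (2S)-N-[(E)-4-(4-benzyloxy-3-methoxyphenyl)but-2-enoyl]bornane-10,2-sultam
Conditions: RuCl2(H2IMes)(=CH-C6H4-2-O-i-Pr) (second-generation Hoveyda–Grubbs catalyst, 5 mol%), 1,4-benzoquinone (10 mol%), CH2Cl2, 40 °C
Reagents that add atoms: none
Why: Olefin cross-metathesis between a readily dimerising terminal allylarene and an electron-poor acrylamide-type alkene, which favours the cross product and the E isomer under thermodynamic control. The neutral conditions avoid base-induced migration of the double bond towards the arene, and benzoquinone suppresses ruthenium hydride-mediated alkene migration.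

Step 4
Reactants: 7 trimethylsilylmethanol
Product: 8 chloromethyl trimethylsilylmethyl ether
Conditions: (CH2O)n, HCl (gas), 0 °C, neat; dry over CaCl2, distil
Reagents that add atoms: paraformaldehyde (as formaldehyde), C=O; hydrogen chloride, Cl
Why: Chloromethylation of a primary alcohol (hemiformal formation, then replacement of OH by chloride), the standard preparation of α-chloro ethers; 8 is moisture-sensitive and is handled as a suspected carcinogen.

Step 5
Reactants: 6 (2S)-N-[(E)-4-(4-benzyloxy-3-methoxyphenyl)but-2-enoyl]bornane-10,2-sultam, 8 chloromethyl trimethylsilylmethyl ether (3 equiv)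
Product: 10 (2S)-N-{[(3R,4R)-4-(4-benzyloxy-3-methoxybenzyl)oxolan-3-yl]carbonyl}bornane-10,2-sultam, via parent carbonyl ylide 9 (not isolated)
Conditions: CsF (3.5 equiv, dried, added in portions), MeCN, 0 °C to rt; crystallisation or chromatography to remove the minor diastereomer
Reagents that add atoms: none
Why: Proposed new method: fluoride attack on silicon of 8 triggers 1,3-elimination of Me3SiF and chloride to give the non-stabilised ylide 9, a nucleophilic 4π dipole that adds in a concerted, suprafacial [3+2] (4π + 2π) cycloaddition to the electron-poor C8=C8' bond of 6, so the oxolane closes in an intermolecular cycloaddition mode by simultaneous formation of C8–C9 and C8'–C9'. The closest known reaction types are the CsF-mediated addition of this same ylide to achiral acrylates, fumarates and enones, and the auxiliary-controlled additions of the analogous fluoride-generated thiocarbonyl ylide and of non-stabilised azomethine ylides to N-enoyl camphorsultams; what is new is facial control of the oxygen ylide by the sultam. The trans relation of C8 and C8' is a matter of stereospecificity, the E geometry of 6 being copied into the ring. The absolute configuration of both centres is set by the (2S)-sultam: in the reactive conformer (C=O anti to SO2, enoyl s-cis) the pseudo-axial sulfonyl oxygen covers the re face of C8, so the small ylide should approach the si face and give 3R,4R. No Lewis acid is used, because fluoride would remove a magnesium-type centre as its insoluble fluoride and because 9 adds to the free enoyl compound without activation. The step needs chemoselectivity for cycloaddition over γ-deprotonation at the doubly activated benzylic C7' methylene; keeping 8 in excess over fluoride by portionwise addition of CsF keeps free basic fluoride low. The minor (3S,4S) adduct is a diastereomer of 10 and is to be removed by crystallisation or chromatography, so a single stereoisomer is carried forward whatever the level of induction.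

Step 6
Reactants: 10 (2S)-N-{[(3R,4R)-4-(4-benzyloxy-3-methoxybenzyl)oxolan-3-yl]carbonyl}bornane-10,2-sultam
Product: 11 (3R,4R)-4-(4-benzyloxy-3-methoxybenzyl)-N-methoxy-N-methyloxolane-3-carboxamide
Conditions: MeONHMe·HCl, Me3Al, CH2Cl2, 0 °C to 40 °C; then 1 M HCl
Reagents that add atoms: N,O-dimethylhydroxylamine hydrochloride, Cl.CNOC
Why: Weinreb amide formation by aminolysis of the activated N-acyl sulfonamide with the chloroaluminium amide of N,O-dimethylhydroxylamine, a known way of cleaving N-acyl camphorsultams; sultam 3 is recovered and C8 is safe because trans is the thermodynamically favoured arrangement.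

Step 7
Reactants: 12 4-bromo-2,6-dimethoxyphenol
Product: 13 2-(benzyloxy)-5-bromo-1,3-dimethoxybenzene
Conditions: BnBr, K2CO3, DMF, rt
Reagents that add atoms: benzyl bromide, BrCc1ccccc1
Why: Williamson ether synthesis; the flanking methoxy groups slow but do not prevent O-alkylation of the phenoxide in a dipolar aprotic solvent.

Step 8
Reactants: 13 2-(benzyloxy)-5-bromo-1,3-dimethoxybenzene, 11 (3R,4R)-4-(4-benzyloxy-3-methoxybenzyl)-N-methoxy-N-methyloxolane-3-carboxamide
Product: 15 [(3R,4R)-4-(4-benzyloxy-3-methoxybenzyl)oxolan-3-yl](4-benzyloxy-3,5-dimethoxyphenyl)methanone, via aryllithium 14 (not isolated)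
Conditions: 13, n-BuLi, THF, −78 °C; then 11, −78 to −20 °C; aq. NH4Cl
Reagents that add atoms: none
Why: Bromine–lithium exchange followed by Weinreb ketone synthesis; the chelated tetrahedral adduct persists until work-up so over-addition is excluded, and addition at −78 °C outpaces deprotonation at C8, so neither epimerisation nor β-elimination of the ring oxygen is expected.

Step 9
Reactants: 15 [(3R,4R)-4-(4-benzyloxy-3-methoxybenzyl)oxolan-3-yl](4-benzyloxy-3,5-dimethoxyphenyl)methanone
Product: 16 (S)-[(3R,4R)-4-(4-benzyloxy-3-methoxybenzyl)oxolan-3-yl](4-benzyloxy-3,5-dimethoxyphenyl)methanol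
Conditions: LiBH(s-Bu)3, THF, −78 °C; aq. NH4Cl
Reagents that add atoms: none
Why: Diastereoselective ketone reduction under Felkin–Anh control: with the C8' ring branch as the large α-substituent anti to the incoming hydride and the C8 hydrogen beside the attack trajectory, the bulky hydride should add to the face that gives 7S. A chelate between the carbonyl and ring oxygens would expose the same face, so both models agree.

Step 10
Reactants: 16 (S)-[(3R,4R)-4-(4-benzyloxy-3-methoxybenzyl)oxolan-3-yl](4-benzyloxy-3,5-dimethoxyphenyl)methanol
Product: 17 (S)-(4-hydroxy-3,5-dimethoxyphenyl)[(3R,4R)-4-(4-hydroxy-3-methoxybenzyl)oxolan-3-yl]methanol (CNP0307127.1)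
Conditions: H2 (1 atm), 10% Pd/C, EtOAc, rt, stopped at full debenzylation
Reagents that add atoms: none
Why: Hydrogenolysis of aryl benzyl ethers, which in a neutral aprotic solvent is much faster than cleavage of the secondary benzylic C7–O bond; acid is excluded because the p-hydroxybenzylic alcohol of 17 ionises easily.

## Compound list

1 | eugenol (4-allyl-2-methoxyphenol) | COc1cc(CC=C)ccc1O | starting material
2 | 4-allyl-1-(benzyloxy)-2-methoxybenzene | COc1cc(CC=C)ccc1OCc1ccccc1 | intermediate
3 | (2S)-bornane-10,2-sultam, (1R,2S,4S), the (+)-camphorsultam | O=S1(=O)N[C@H]2C[C@@H]3CC[C@@]2(C1)C3(C)C | starting material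
4 | sodium salt of (2S)-bornane-10,2-sultam | [Na+].O=S1(=O)[N-][C@H]2C[C@@H]3CC[C@@]2(C1)C3(C)C | intermediate (not isolated)
5 | (2S)-N-acryloylbornane-10,2-sultam | C=CC(=O)N1[C@H]2C[C@@H]3CC[C@@]2(CS1(=O)=O)C3(C)C | intermediate
6 | (2S)-N-[(E)-4-(4-benzyloxy-3-methoxyphenyl)but-2-enoyl]bornane-10,2-sultam | COc1cc(C/C=C/C(=O)N2[C@H]3C[C@@H]4CC[C@@]3(CS2(=O)=O)C4(C)C)ccc1OCc1ccccc1 | intermediate
7 | trimethylsilylmethanol | C[Si](C)(C)CO | starting material
8 | chloromethyl trimethylsilylmethyl ether | C[Si](C)(C)COCCl | intermediate
9 | formaldehyde O-methylide (parent carbonyl ylide) | C=[O+][CH2-] | intermediate (not isolated)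
10 | (2S)-N-{[(3R,4R)-4-(4-benzyloxy-3-methoxybenzyl)oxolan-3-yl]carbonyl}bornane-10,2-sultam | COc1cc(C[C@H]2COC[C@@H]2C(=O)N2[C@H]3C[C@@H]4CC[C@@]3(CS2(=O)=O)C4(C)C)ccc1OCc1ccccc1 | intermediate
11 | (3R,4R)-4-(4-benzyloxy-3-methoxybenzyl)-N-methoxy-N-methyloxolane-3-carboxamide | COc1cc(C[C@H]2COC[C@@H]2C(=O)N(C)OC)ccc1OCc1ccccc1 | intermediate
12 | 4-bromo-2,6-dimethoxyphenol | COc1cc(Br)cc(OC)c1O | starting material
13 | 2-(benzyloxy)-5-bromo-1,3-dimethoxybenzene | COc1cc(Br)cc(OC)c1OCc1ccccc1 | intermediate
14 | (4-benzyloxy-3,5-dimethoxyphenyl)lithium | [Li]c1cc(OC)c(OCc2ccccc2)c(OC)c1 | intermediate (not isolated)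
15 | [(3R,4R)-4-(4-benzyloxy-3-methoxybenzyl)oxolan-3-yl](4-benzyloxy-3,5-dimethoxyphenyl)methanone | COc1cc(C[C@H]2COC[C@@H]2C(=O)c2cc(OC)c(OCc3ccccc3)c(OC)c2)ccc1OCc1ccccc1 | intermediate
16 | (S)-[(3R,4R)-4-(4-benzyloxy-3-methoxybenzyl)oxolan-3-yl](4-benzyloxy-3,5-dimethoxyphenyl)methanol | COc1cc(C[C@H]2COC[C@@H]2[C@H](O)c2cc(OC)c(OCc3ccccc3)c(OC)c2)ccc1OCc1ccccc1 | intermediate
17 | (S)-(4-hydroxy-3,5-dimethoxyphenyl)[(3R,4R)-4-(4-hydroxy-3-methoxybenzyl)oxolan-3-yl]methanol; (7S,8R,8'R) in lignan numbering | COc1cc(C[C@H]2COC[C@@H]2[C@H](O)c2cc(OC)c(O)c(OC)c2)ccc1O | target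

## Step count and risks

Total steps: 10. Longest linear sequence: 7 steps (1 → 2 → 6 → 10 → 11 → 15 → 16 → 17, or equally from 3 through 5).

**Step 5 (key step, the one step beyond known chemistry).** The most likely failure is weak facial selectivity. The uncatalysed addition of a small, very reactive dipole has an early transition state that may feel the auxiliary only moderately, so 10 may have to be separated from much of its diastereomer. The second risk is fluoride-induced migration of the C8=C8' bond towards the arene, which would remove the acceptor alkene. The fallback uses known chemistry only, sets out from 2 and returns at 10.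
- Cross-metathesis of 2 with methyl acrylate under the conditions of step 3 would give methyl (E)-4-(4-benzyloxy-3-methoxyphenyl)but-2-enoate F1.
- The known fluoride-mediated addition of 9 (from 8 and CsF) to this simple enoate would give racemic methyl trans-4-(4-benzyloxy-3-methoxybenzyl)oxolane-3-carboxylate F2.
- Heating F2 in toluene with the dimethylaluminium amide of the sultam F3 (made from 3 and Me3Al) would move the acyl group onto the auxiliary. This gives 10 together with its (3S,4S)-diastereomer F4, and the two are separated by crystallisation or chromatography.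
- This is a resolution through the same auxiliary and costs at most half of the material. It answers the selectivity risk but not the migration risk.

**Step 3.** The likely failures are slow turnover with the bulky, chelating acryloyl sultam and migration of the allyl double bond into conjugation before metathesis, which would shorten the chain by one carbon. The fallback replaces metathesis by carbonyl olefination, sets out from 2 and 3 and returns at 6.
- Oxidative cleavage of the allyl group of 2 (OsO4 catalytic, NaIO4; Lemieux–Johnson) would give (4-benzyloxy-3-methoxyphenyl)acetaldehyde F5.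
- Sultam 3 is acylated through 4 with bromoacetyl bromide to (2S)-N-(bromoacetyl)bornane-10,2-sultam F6.
- F6 with P(OEt)3 (Arbuzov) gives (2S)-N-[(diethoxyphosphoryl)acetyl]bornane-10,2-sultam F7.
- Horner–Wadsworth–Emmons olefination of F5 with F7 under LiCl and i-Pr2NEt in MeCN gives 6.

**Step 6.** The likely failure is sluggish or misdirected aminolysis, because the acyl carbon is α-branched and the aluminium amide may attack slowly or at sulfur. The fallback separates cleavage from amide formation, sets out from 10 and returns at 11. Hydrolysis with LiOH and H2O2 in aqueous THF would give (3R,4R)-4-(4-benzyloxy-3-methoxybenzyl)oxolane-3-carboxylic acid F8 with recovery of 3. Coupling of F8 with MeONHMe·HCl (1,1'-carbonyldiimidazole, CH2Cl2) gives 11.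

**Step 9.** The likely failure is insufficient face selectivity at C7, because the two α-substituents of C8 are both ring carbons and differ less in size than in open-chain cases. The fallback changes from substrate control to reagent control, sets out from 15 and returns at 16. Reduction with BH3·SMe2 and the (R)-B-methyl oxazaborolidine derived from (R)-diphenylprolinol (Corey–Bakshi–Shibata reduction) should deliver hydride to the same face, with the aryl group acting as the large substituent. It makes no new compound (F0).

**Step 10.** The likely failure is over-reduction: hydrogenolysis of the C7–O bond, which is activated by the electron-rich ring once the para-phenol is free. The fallback removes the benzyl groups before the benzylic alcohol exists, sets out from 15 and returns at 17.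
- Hydrogenolysis of 15 (H2, 10% Pd/C, EtOAc) gives [(3R,4R)-4-(4-hydroxy-3-methoxybenzyl)oxolan-3-yl](4-hydroxy-3,5-dimethoxyphenyl)methanone F9.
- Silylation (t-BuMe2SiCl, imidazole, DMF) gives the bis(tert-butyldimethylsilyl) ether of that ketone F10.
- Reduction with LiBH(s-Bu)3 as in step 9 gives the bis(tert-butyldimethylsilyl) ether of 17 F11.
- Bu4NF buffered with AcOH in THF at 0 °C releases 17.

## Further compounds

F1 | step 5 | methyl (E)-4-(4-benzyloxy-3-methoxyphenyl)but-2-enoate | COc1cc(C/C=C/C(=O)OC)ccc1OCc1ccccc1
F2 | step 5 | methyl trans-4-(4-benzyloxy-3-methoxybenzyl)oxolane-3-carboxylate, racemic (3R,4R enantiomer drawn) | COc1cc(C[C@H]2COC[C@@H]2C(=O)OC)ccc1OCc1ccccc1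
F3 | step 5 | dimethylaluminium amide of (2S)-bornane-10,2-sultam | C[Al](C)N1[C@H]2C[C@@H]3CC[C@@]2(CS1(=O)=O)C3(C)C
F4 | step 5 | (2S)-N-{[(3S,4S)-4-(4-benzyloxy-3-methoxybenzyl)oxolan-3-yl]carbonyl}bornane-10,2-sultam | COc1cc(C[C@@H]2COC[C@H]2C(=O)N2[C@H]3C[C@@H]4CC[C@@]3(CS2(=O)=O)C4(C)C)ccc1OCc1ccccc1
F5 | step 3 | (4-benzyloxy-3-methoxyphenyl)acetaldehyde | COc1cc(CC=O)ccc1OCc1ccccc1
F6 | step 3 | (2S)-N-(bromoacetyl)bornane-10,2-sultam | O=C(CBr)N1[C@H]2C[C@@H]3CC[C@@]2(CS1(=O)=O)C3(C)C
F7 | step 3 | (2S)-N-[(diethoxyphosphoryl)acetyl]bornane-10,2-sultam | CCOP(=O)(CC(=O)N1[C@H]2C[C@@H]3CC[C@@]2(CS1(=O)=O)C3(C)C)OCC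
F8 | step 6 | (3R,4R)-4-(4-benzyloxy-3-methoxybenzyl)oxolane-3-carboxylic acid | COc1cc(C[C@H]2COC[C@@H]2C(=O)O)ccc1OCc1ccccc1
F0 | step 9 | none | none
F9 | step 10 | [(3R,4R)-4-(4-hydroxy-3-methoxybenzyl)oxolan-3-yl](4-hydroxy-3,5-dimethoxyphenyl)methanone | COc1cc(C[C@H]2COC[C@@H]2C(=O)c2cc(OC)c(O)c(OC)c2)ccc1O
F10 | step 10 | {(3R,4R)-4-[4-(tert-butyldimethylsilyloxy)-3-methoxybenzyl]oxolan-3-yl}[4-(tert-butyldimethylsilyloxy)-3,5-dimethoxyphenyl]methanone | COc1cc(C[C@H]2COC[C@@H]2C(=O)c2cc(OC)c(O[Si](C)(C)C(C)(C)C)c(OC)c2)ccc1O[Si](C)(C)C(C)(C)C
F11 | step 10 | (S)-{(3R,4R)-4-[4-(tert-butyldimethylsilyloxy)-3-methoxybenzyl]oxolan-3-yl}[4-(tert-butyldimethylsilyloxy)-3,5-dimethoxyphenyl]methanol | COc1cc(C[C@H]2COC[C@@H]2[C@H](O)c2cc(OC)c(O[Si](C)(C)C(C)(C)C)c(OC)c2)ccc1O[Si](C)(C)C(C)(C)C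
A1 | alternative 1 | all-trans 3-(4-benzyloxy-3-methoxybenzyl)-4-[2-(4-benzyloxy-3,5-dimethoxyphenyl)-1,3-dithian-2-yl]-5-[(1R,2S,5R)-menthyloxy]dihydrofuran-2(3H)-one | COc1cc(C[C@H]2C(=O)O[C@@H](O[C@@H]3C[C@H](C)CC[C@H]3C(C)C)[C@@H]2C2(c3cc(OC)c(OCc4ccccc4)c(OC)c3)SCCCS2)ccc1OCc1ccccc1
A2 | alternative 1 | (5R)-5-[(1R,2S,5R)-menthyloxy]furan-2(5H)-one | O=C1C=C[C@H](O[C@@H]2C[C@H](C)CC[C@H]2C(C)C)O1
A3 | alternative 1 | 2-(4-benzyloxy-3,5-dimethoxyphenyl)-1,3-dithiane | COc1cc(C2SCCCS2)cc(OC)c1OCc1ccccc1
A4 | alternative 1 | 4-benzyloxy-3-methoxybenzyl bromide | COc1cc(CBr)ccc1OCc1ccccc1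
A5 | alternative 2 | 2,2-dimethyl-1-oxa-2-silacyclopentane with the 5-(4-benzyloxy-3,5-dimethoxyphenyl) group (C7) and the 4-[1-(4-benzyloxy-3-methoxyphenyl)-3-(tert-butyldiphenylsilyloxy)propan-2-yl] branch (C8) cis | COc1cc(C[C@H]([C@@H]2C[Si](C)(C)O[C@@H]2c2cc(OC)c(OCc3ccccc3)c(OC)c2)CO[Si](c2ccccc2)(c2ccccc2)C(C)(C)C)ccc1OCc1ccccc1
A6 | alternative 2 | hydrodimethylsilyl ether of the C7 allylic alcohol with a C8=C9 methylene group and the C8' stereocentre in place | COc1cc(C[C@H](C(=C)[C@H](O[SiH](C)C)c2cc(OC)c(OCc3ccccc3)c(OC)c2)CO[Si](c2ccccc2)(c2ccccc2)C(C)(C)C)ccc1OCc1ccccc1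
A7 | alternative 3 | O7-tert-butyldimethylsilyl, bis-O-benzyl derivative of 17 | COc1cc(C[C@H]2COC[C@@H]2[C@H](O[Si](C)(C)C(C)(C)C)c2cc(OC)c(OCc3ccccc3)c(OC)c2)ccc1OCc1ccccc1
A8 | alternative 3 | N-hydroxyphthalimide ester of the O-alkylated glycolic acid carrying the C8 vinyl group and the silylated C7 carbinol | C=C[C@H](COCC(=O)ON1C(=O)c2ccccc2C1=O)[C@H](O[Si](C)(C)C(C)(C)C)c1cc(OC)c(OCc2ccccc2)c(OC)c1
A9 | alternative 3 | 1-(benzyloxy)-4-iodo-2-methoxybenzene | COc1cc(I)ccc1OCc1ccccc1
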